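Before we add more catalyst or more time to this flask, we reckon in catalyst rather than in hours.

    reagent + free catalyst → catalyst intermediate A (k1 = 75.9 /M/s)
    starting material + free catalyst → spent catalyst (k2 = 0.0287 /M/s)
    starting material + catalyst intermediate C ⇌ catalyst intermediate D (K3 = 110 /M, k3 = 428 /M/s)
    catalyst intermediate D → free catalyst + product (k4 = 11.0 /s)
    reagent + by-product ⇌ idle adduct, settled at all times (K5 = 250 /M)
    catalyst intermediate B → catalyst intermediate C (k6 = 1.01 /s)
    catalyst intermediate A → by-product + catalyst intermediate B (k7 = 0.998 /s)

starting material 42 mM; reagent 21.0 mM; free catalyst 84 µM; time 1.5 h

- amounts and yields of by-product count idle adduct too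
- run time (flask): 1.5 h

- part of the starting material that has reacted at 1.5 h
- share of the unused reagent that is free and not bound as idle adduct, at 1.5 h

Reagent is the limiting reagent, and it is used one for one with starting material. Free catalyst meets reagent and turns over, or meets starting material and is lost. The selectivity factor k1/k2 is 2640. So each mM of reagent used costs c(starting material)/(that factor × c(free reagent)) of catalyst, a rule without time or catalyst charge in it.

Idle adduct makes the bill grow. Its balance puts the free share of unused reagent at one over (one plus K5 × c(free by-product)). Late in the run that share is near 16.0%, and c(starting material) is near 21.0 mM. The catalyst price of cutting unused reagent by a factor e is then 49.6 µM.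

Early, the share is near one and the price is nearer 15.9 µM. We charge the first half of the reagent at that early price, about 11.0 µM. The remaining 73.0 µM of catalyst should bring unused reagent down to 2.41 mM. Our reckoning is c near 44.3% and fr near 19.8%. This lets the whole catalyst charge be paid out. We assume so because the half-life of reagent by step 1 alone, with the other concentrations held at their charge, is 1.8 min, shorter than 1.5 h.

The neighbour flask has 0.034 mM of free catalyst, with its other charges and the time as in this flask. It pays the same bill along the same path, but it has less to pay with. The gap is about one price, so it should stop with about e times our flask's unused reagent.

The forecast gives 45.2% (44.3% to 46%) and 18.7% (17.8% to 20%), with c above ours, and it says the catalyst would be exhausted “because free reagent collapses”.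

The flask gives 45.6% and 18.6%.

At 1.50 h this flask has 96.0% of its catalyst spent, so 3.38 µM is still unpaid. Unused reagent, free and bound, stands at 1.93 mM, and the price says that sum can fall to 1.80 mM. Ten times the time gives 1.79 mM, with c at 45.9%, so the flask is close to rest.

For the neighbour flask, one catalyst gap at this price multiplies our unused reagent to 5.28 mM, which means c near 37.4%. The computed neighbour flask gives 35.9%, with 94.5% of its catalyst spent.

All constants are invented.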